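The runs stem from a simulated flask for substances that don't exist, noise included.

The early minutes speak against your hunch that birch will follow elm in percent. At 5.00 min, birch still holds 90.8% of its E as solid and elm 82.0%, yet per litre they have lost solid at nearly the same pace, 0.0144 M min⁻¹ and 0.0140 M min⁻¹. So we count solid per litre, not percent.

| flask | E | D | remark | time |
|---|---|---|---|---|
| birch | 0.78 M | 2 equiv | the very flask that is asked about, followed so far |  |
| elm | 0.39 M | 2 equiv | run made earlier |  |
| flask | 0.78 M | 2.00 equiv |  | 30 min |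

| run | time / min | E / % | L / % | J / % |
|---|---|---|---|---|
| birch | 0.500 | 98.6 | 0 | 1.7 |
| birch | 1.33 | 96.3 | 0.4 | 0.1 |
| birch | 2.50 | 96.8 | 2.1 | 0.6 |
| birch | 4.00 | 92.4 | 1.1 | 0.6 |
| birch | 5.00 | 90.8 | 1.8 | 2.5 |
| elm | 2.50 | 93.1 | 0.2 | 0 |
| elm | 5.00 | 82.0 | 1.0 | 0 |
| elm | 8.00 | 71.5 | 2.2 | 1.3 |
| elm | 15.0 | 55.2 | 4.6 | 8.2 |
| elm | 30.0 | 21.6 | 13.1 | 17.1 |

(readings scatter by 1 percentage point)

- the E standing at 30 min, as a percentage of the E charged (only what is still solid)
- the L standing at 30 min, as a percentage of the E charged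
- the J standing at 30 min, as a percentage of the E charged
- the Q standing at 30 min, as a percentage of the E charged

- given per volume of solution although it is solid: E
- at the start none of E is in solution

Over its whole 30.0 min, elm averages 0.0102 M min⁻¹, slower than its start, and we take that pace for birch over the same span. Birch's charge of 0.78 M then lasts 76.5 min. We call this the emptying time, the charge of solid over its loss per minute, taken as steady and so zero-order in the solid, and we count turnovers against it.

At 30 min, birch has run 0.392 of a turnover, so we expect 60.8% of E still solid. Elm reaches the same count at 15.0 min, with L at 4.6% and J at 8.2%. Birch has twice elm's charged [D], so we take those as lower marks. Q needs L or J first, so we expect it to trail them, and we expect the rest of what left the solid to be dissolved E.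

The forecast gives E 52%, L 6%, J 7% and Q 24%, holding that “the monoadducts convert faster to Q”. The flask gives E 55.8%, L 7.26%, J 12.3% and Q 6.02%.

    X + D → L + G (k = 3.80 × 10⁻⁴ M⁻¹ s⁻¹)
    X + D → J + G (k = 4.50 × 10⁻⁴ M⁻¹ s⁻¹)
    D + L → Q + G (k = 4.50 × 10⁻⁴ M⁻¹ s⁻¹)
    D + J → Q + G (k = 1.50 × 10⁻⁴ M⁻¹ s⁻¹)
    X + L → Z (k = 0.00110 M⁻¹ s⁻¹)
    E ⇌ X, rate k6*(cs6 - [X]) while solid is left; crystals form when [X] > cs6 (solubility = 0.400 M, k = 6.30 × 10⁻⁴ s⁻¹)

Our count of 0.392 of a turnover gave 60.8% of E as solid where the flask holds 55.8%, so the solid in the flask went 5 percentage points further than we counted. In the flask, half of the dissolving of E up to 30 min was done by 13.6 min, but half of the loss of X (dissolved E) + D to J + G up to then only by 18.0 min. The same flask read at 50 min counts 0.654 of a turnover, which means 34.6% of E as solid, and it holds 30.7%.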